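**Retrosynthetic overview**
- The target is a hetero-trimer of one resveratrol (unit A) and two oxyresveratrols (units B and C), joined by two 2,3-trans-2,3-diaryl-2,3-dihydrobenzofurans with all four centres S. Stilbene numbering used below: C7/C8 are the olefinic carbons (C8 next to the 3,5-dihydroxyphenyl ring), C10 is the resorcinol carbon ortho to the olefin, C3 is the carbon between the two oxygens of a 2,4-dihydroxyphenyl ring.
- Last cut: the dihydrobenzofuran on the resveratrol ring (C8 of unit B to C10 of unit A, then O to C7), giving resveratrol plus an enantiopure oxyresveratrol dehydrodimer. Forward, this is a crossed oxidative [3+2] coupling of two unprotected polyphenols.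
- The dimer: the dihydrobenzofuran on unit B (C8 of unit C to C3 of unit B, then the 2-O to C7), giving two oxyresveratrols by oxidative dehydrodimerisation. The racemate is resolved on a chiral phase.
- Ring order: the benzofuran on unit B first (it needs unit B as a free stilbene phenoxyl radical), the benzofuran on unit A second. No protecting groups.

Assumption: the target SMILES is read as an E-stilbene with both dihydrobenzofurans 2,3-trans and (2S,3S); a racemate is written as its two enantiomers joined by a dot.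

**Step 1**
Reactants: 1 oxyresveratrol (two molecules)
Product: 3 racemic trans-dehydrodimer rac-5-[(E)-2-[(2S*,3S*)-2-(2,4-dihydroxyphenyl)-3-(3,5-dihydroxyphenyl)-4-hydroxy-2,3-dihydro-1-benzofuran-7-yl]ethenyl]benzene-1,3-diol, via quinone methide 2 (not isolated)
Conditions: AgOAc (0.6 equiv per 1), MeOH, 50 °C, dark, 1 h, stop near half conversion; filter, recover 1, C18 prep. HPLC
Reagents that add atoms: none
Why: Biomimetic oxidative phenol coupling (8–3′ dehydrodimerisation of a 4-hydroxystilbene): AgOAc (monovalent silver) takes one electron and one proton from the 4-OH of each stilbene, C8 of one radical bonds to C3 of the other (ortho to the radical oxygen, between the two ring oxygens), rearomatisation gives quinone methide 2, and 5-exo oxa-Michael addition of the neighbouring 2-OH closes the dihydrobenzofuran with the two new centres 2,3-trans (aryl groups anti in the closing transition state, also the thermodynamic isomer) but racemic.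

**Step 2**
Reactants: 3 racemic trans-dehydrodimer
Product: 4 5-[(E)-2-[(2S,3S)-2-(2,4-dihydroxyphenyl)-3-(3,5-dihydroxyphenyl)-4-hydroxy-2,3-dihydro-1-benzofuran-7-yl]ethenyl]benzene-1,3-diol
Conditions: prep. HPLC, amylose tris(3,5-dimethylphenylcarbamate) chiral phase, hexane/EtOH/0.1% HCO2H; ECD assignment
Reagents that add atoms: none
Why: Resolution of enantiomers by chromatography on a polysaccharide chiral stationary phase (no bond is made or broken), a separation type established for 2,3-diaryl-2,3-dihydrobenzofuran stilbene dimers, with the (2S,3S) antipode identified by comparing its measured electronic circular dichroism spectrum with the calculated one.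

**Step 3**
Reactants: 4 (2S,3S)-dehydrodimer; 5 resveratrol (5 equiv)
Product: 7 (2S,3S)-2-[(2S,3S)-2-(2,4-dihydroxyphenyl)-3-(3,5-dihydroxyphenyl)-4-hydroxy-2,3-dihydro-1-benzofuran-7-yl]-3-(3,5-dihydroxyphenyl)-4-[(E)-2-(4-hydroxyphenyl)ethenyl]-2,3-dihydro-1-benzofuran-6-ol, via quinone methide 6 (not isolated)
Conditions: RuCl3·3H2O (2.2 equiv, added over 2 h), MeOH/H2O 1:1, rt, dark; NaHCO3 quench; Sephadex LH-20 (MeOH), then C18 prep. HPLC
Reagents that add atoms: none
Why: Biomimetic crossed oxidative [3+2] phenol–stilbene coupling of the ε-viniferin (8–10′) type: the stilbene phenol of 4 is the most electron-rich and is oxidised first by RuCl3 (trivalent ruthenium), its C8 radical bonds to C10 of resveratrol (ortho to the olefin-bearing carbon, activated by both resorcinol OH groups), loss of a second electron and rearomatisation give quinone methide 6, and the adjacent resorcinol OH adds 5-exo to the methide carbon to set the two new centres 2,3-trans, while their sense relative to the existing ring is not controlled, so 7 is separated from its (2R,3R) diastereomer by HPLC.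

**Compound list**
1 | oxyresveratrol, 4-[(E)-2-(3,5-dihydroxyphenyl)ethenyl]benzene-1,3-diol | Oc1ccc(/C=C/c2cc(O)cc(O)c2)c(O)c1 | starting material
2 | racemic quinone methide, 4-[(1E,2RS)-2-{2,6-dihydroxy-3-[(E)-2-(3,5-dihydroxyphenyl)ethenyl]phenyl}-2-(3,5-dihydroxyphenyl)ethylidene]-3-hydroxycyclohexa-2,5-dien-1-one | O=C1C=C/C(=C\[C@@H](c2cc(O)cc(O)c2)c2c(O)ccc(/C=C/c3cc(O)cc(O)c3)c2O)C(O)=C1.O=C1C=C/C(=C\[C@H](c2cc(O)cc(O)c2)c2c(O)ccc(/C=C/c3cc(O)cc(O)c3)c2O)C(O)=C1 | intermediate
3 | racemic trans-dehydrodimer, rac-5-[(E)-2-[(2S*,3S*)-2-(2,4-dihydroxyphenyl)-3-(3,5-dihydroxyphenyl)-4-hydroxy-2,3-dihydro-1-benzofuran-7-yl]ethenyl]benzene-1,3-diol | Oc1cc(O)cc(/C=C/c2ccc(O)c3c2O[C@H](c2ccc(O)cc2O)[C@H]3c2cc(O)cc(O)c2)c1.Oc1cc(O)cc(/C=C/c2ccc(O)c3c2O[C@@H](c2ccc(O)cc2O)[C@@H]3c2cc(O)cc(O)c2)c1 | intermediate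
4 | 5-[(E)-2-[(2S,3S)-2-(2,4-dihydroxyphenyl)-3-(3,5-dihydroxyphenyl)-4-hydroxy-2,3-dihydro-1-benzofuran-7-yl]ethenyl]benzene-1,3-diol | Oc1cc(O)cc(/C=C/c2ccc(O)c3c2O[C@H](c2ccc(O)cc2O)[C@H]3c2cc(O)cc(O)c2)c1 | intermediate
5 | resveratrol, 5-[(E)-2-(4-hydroxyphenyl)ethenyl]benzene-1,3-diol | Oc1ccc(/C=C/c2cc(O)cc(O)c2)cc1 | starting material
6 | quinone methide, (2S,3S,7E)-2-(2,4-dihydroxyphenyl)-3-(3,5-dihydroxyphenyl)-7-[(2S)-2-(3,5-dihydroxyphenyl)-2-{2,4-dihydroxy-6-[(E)-2-(4-hydroxyphenyl)ethenyl]phenyl}ethylidene]-2,3-dihydro-1-benzofuran-4(7H)-one | Oc1ccc(/C=C/c2cc(O)cc(O)c2[C@H](c2cc(O)cc(O)c2)/C=C2\C=CC(=O)C3=C2O[C@H](c2ccc(O)cc2O)[C@H]3c2cc(O)cc(O)c2)cc1 | intermediate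
7 | (2S,3S)-2-[(2S,3S)-2-(2,4-dihydroxyphenyl)-3-(3,5-dihydroxyphenyl)-4-hydroxy-2,3-dihydro-1-benzofuran-7-yl]-3-(3,5-dihydroxyphenyl)-4-[(E)-2-(4-hydroxyphenyl)ethenyl]-2,3-dihydro-1-benzofuran-6-ol | Oc1ccc(/C=C/c2cc(O)cc3c2[C@H](c2cc(O)cc(O)c2)[C@@H](c2ccc(O)c4c2O[C@H](c2ccc(O)cc2O)[C@H]4c2cc(O)cc(O)c2)O3)cc1 | target

**Totals**
Total step count: 3. Longest linear sequence: 3 (1 → 3 → 4 → 7).

**Steps most likely to fail, with fallbacks**

Step 3 (highest risk). Both partners are free polyphenols. Resveratrol can self-couple, the cross-coupling can run in the reverse sense (C8 of resveratrol to a resorcinol ring of 4), and other ring positions can be attacked. The new ring forms in both facial senses, so a yield of a few percent is expected. The HCl formed may also open the acid-labile ring of 4.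
Fallback: make the acceptor non-oxidisable so that only 4 can be the oxidised partner. It sets out from 5 (4 is used unchanged) and comes back at 7. Compound 5 is acetylated at the exposed para-phenol with immobilised Candida antarctica lipase B and vinyl acetate in t-BuOMe at 40 °C, giving 4′-O-acetylresveratrol F1. Compound 4 is then oxidised with PhI(OAc)2 (1.05 equiv, slow addition) in (CF3)2CHOH/CH2Cl2 at −20 °C in the presence of F1 (4 equiv). This is a two-electron oxidative Friedel–Crafts/oxa-Michael cascade through the same quinone methide logic and gives the mono-acetate of the trimer F2, again separated from its (2R,3R) diastereomer. K2CO3 in MeOH at 0 °C removes the acetate to give 7.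

Step 1. The C–C bond may form at C5 instead of C3, and ring closure may go through the 4-OH instead of the 2-OH. The wanted isomer may therefore be a minor component of the dehydrodimer fraction, and 3 can be over-oxidised.
Fallback: block C5. This fallback replaces 1 itself, so it sets out from two further commercial materials in place of compound 1 and comes back at 3. 5-Bromo-2,4-dihydroxybenzaldehyde F3 and 3,5-dihydroxyphenylacetic acid F4 are condensed with piperidine and 1-methylimidazole in polyethylene glycol at 130 °C (decarboxylative Knoevenagel condensation through the para-quinone methide), giving (E)-5-bromo-oxyresveratrol F5. AgOAc in MeOH then gives the racemic dibromo dehydrodimer F6; C3 is now the only free carbon ortho to the radical oxygen, and the bromine next to the 4-OH makes that oxygen the poorer nucleophile. Pd(PPh3)4 (zerovalent palladium) with HCO2Na in DMF at 80 °C removes both bromines without touching the stilbene and gives 3.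

Step 2. The enantiomers of 3 may not separate at preparative loading, or the ECD assignment may be ambiguous.
Fallback: resolve later, on the larger molecule. It sets out from 3 and comes back at 7. Racemic 3 is taken through the step 3 conditions with 5. C18 HPLC isolates the like diastereomer as the racemic trimer F7 (7 plus its mirror image). Chiral-phase HPLC of F7 then gives 7, with the assignment made by ECD on the trimer.

**Further compounds**
F1 | step 3 | 4′-O-acetylresveratrol, 4-[(E)-2-(3,5-dihydroxyphenyl)ethenyl]phenyl acetate | CC(=O)Oc1ccc(/C=C/c2cc(O)cc(O)c2)cc1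
F2 | step 3 | mono-acetate of 7, 4-[(E)-2-[(2S,3S)-2-[(2S,3S)-2-(2,4-dihydroxyphenyl)-3-(3,5-dihydroxyphenyl)-4-hydroxy-2,3-dihydro-1-benzofuran-7-yl]-3-(3,5-dihydroxyphenyl)-6-hydroxy-2,3-dihydro-1-benzofuran-4-yl]ethenyl]phenyl acetate | CC(=O)Oc1ccc(/C=C/c2cc(O)cc3c2[C@H](c2cc(O)cc(O)c2)[C@@H](c2ccc(O)c4c2O[C@H](c2ccc(O)cc2O)[C@H]4c2cc(O)cc(O)c2)O3)cc1
F3 | step 1 | 5-bromo-2,4-dihydroxybenzaldehyde | O=Cc1cc(Br)c(O)cc1O
F4 | step 1 | 3,5-dihydroxyphenylacetic acid | OC(=O)Cc1cc(O)cc(O)c1
F5 | step 1 | (E)-5-bromo-oxyresveratrol, 4-bromo-6-[(E)-2-(3,5-dihydroxyphenyl)ethenyl]benzene-1,3-diol | Oc1cc(O)c(/C=C/c2cc(O)cc(O)c2)cc1Br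
F6 | step 1 | racemic dibromo dehydrodimer, rac-5-[(E)-2-[(2S*,3S*)-5-bromo-2-(5-bromo-2,4-dihydroxyphenyl)-3-(3,5-dihydroxyphenyl)-4-hydroxy-2,3-dihydro-1-benzofuran-7-yl]ethenyl]benzene-1,3-diol | Oc1cc(O)cc(/C=C/c2cc(Br)c(O)c3c2O[C@H](c2cc(Br)c(O)cc2O)[C@H]3c2cc(O)cc(O)c2)c1.Oc1cc(O)cc(/C=C/c2cc(Br)c(O)c3c2O[C@@H](c2cc(Br)c(O)cc2O)[C@@H]3c2cc(O)cc(O)c2)c1
F7 | step 2 | racemic trimer (7 and its enantiomer) | Oc1ccc(/C=C/c2cc(O)cc3c2[C@H](c2cc(O)cc(O)c2)[C@@H](c2ccc(O)c4c2O[C@H](c2ccc(O)cc2O)[C@H]4c2cc(O)cc(O)c2)O3)cc1.Oc1ccc(/C=C/c2cc(O)cc3c2[C@@H](c2cc(O)cc(O)c2)[C@H](c2ccc(O)c4c2O[C@@H](c2ccc(O)cc2O)[C@@H]4c2cc(O)cc(O)c2)O3)cc1
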